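## Analysis of the target

The target is a biflavonoid ether. A (2S)-flavanone with a 5-hydroxyl, a 7-methoxyl and a 4-hydroxyphenyl group at C2 is joined through its C6 oxygen to C4' of a 5,7-dihydroxyflavone. There is one stereocentre, C2 of the flavanone (S). It stands alone, so it must be set absolutely, and it is benzylic, bound to O1 and β to the C4 ketone. This centre epimerises by retro-oxa-Michael opening of ring C under base and by ionisation of C2–O1 under acid, and a free 4'-hydroxyl helps both pathways. Other sensitive points are the four free phenols, the single methyl ether at C7 next to a free C5 hydroxyl, and the flavone enone and benzylic C2–O1 bond under reducing conditions. The difficulty lies in ring A of the flavanone, which carries three contiguous oxygens of three kinds (C5 OH, C6 OAr, C7 OMe), in the diaryl ether oxygen flanked by two ortho oxygen substituents, and in building two chromanone-type heterocycles without one disturbing the other. The strategy rests on flavone C4a. It belongs to a phloroglucinol ring in which O1, O5 and O7 are mutually meta, so opening C4–C4a leaves a 3,5-dioxygenated phenoxy group with two identical ortho carbons, each activated by three oxygens. Ring A of the flavanone has the same hidden symmetry once O5 and O7 are both methyl ethers, because the axis through C6 and C8a makes the two carbons ortho to O1 equivalent.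

## Retrosynthetic reasoning

**25 to 24 to 23.** The phenols of 25 are released last. The ring B phenol comes from benzyl carbonate 24 by hydrogenolysis, which is neutral and leaves C2 alone. 24 comes from 23 by Lewis-acid ether cleavage with a cation scavenger. This removes both flavone benzyl ethers and, through chelation to the flavanone C4 carbonyl, only the C5 methyl ether. That chelation-directed cleavage is what allows ring A of the flavanone to be carried as a symmetric dimethyl ether.

**23 to 21.** The flavanone is cut at C4–C4a, an intramolecular Friedel–Crafts acylation through mixed anhydride 22. The cut is made here, not at O1–C2, because a ring closure at O1–C2 by conjugate addition is reversible and hard to control in absolute sense, whereas in 21 the stereocentre already exists and takes no part in the bond formation. Ring A of 21 is symmetric, so either ortho carbon gives 23. The forward reaction must acylate without ionising the benzylic C–O bond, which is why ring B carries an electron-poor carbonate.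

**21 to 20 to 14 + 19.** The benzylic C2–O1 bond is made by Mitsunobu inversion between phenol 14 and the (R)-alcohol 19. This is the convergent point: the complete flavone half with a single free hydroxyl meets a small chiral fragment. The ester of 20 is tert-butyl so that it is cleaved by acid. Base would eliminate the β-aryloxy group and cleave the carbonate.

**19 to 18 to 16 + 17, and 16 to 15.** The stereocentre comes from asymmetric transfer hydrogenation of β-keto ester 18. 18 is reached from aldehyde 16 by Lewis-acid-catalysed insertion of diazo ester 17 into the formyl C–H bond, and 16 from 15 by acylation of the phenol.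

**14 to 11 (key disconnection).** The flavone is cut at C4–C4a. The precursor is the (Z)-β-aryloxycinnamic acid 11, and the forward step is an acylation through mixed anhydride 12. The cut is placed here because the nucleophile is the symmetric, triply activated phenoxy ring, so no regiochemical question arises and phenol 9 can be used without prior C-acylation. The free phenol of 11 is only masked in passing, as ester 13.

**11 to 10 to 8 + 9.** The vinyl ether bond O1–C2 of the flavone comes from conjugate addition of the phenoxide of 9 to ynoate 8. Anti addition places the aryloxy and ester groups cis. One acidolysis then converts 10 into 11 by removing the tert-butyl ester and the phenol protecting group together.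

**8 to 7 to 6 to 5.** The ynoate is a one-carbon homologue of aldehyde 5. Corey–Fuchs olefination gives 6, and acetylide 7 derived from it is carboxylated as the tert-butyl ester.

**5 to 3 + 4, and 3 to 2 to 1.** The hindered diaryl ether is made by nucleophilic aromatic substitution of 4 by phenol 3. The formyl group of 4 first activates the substitution and then serves as the handle for the alkyne. 3 comes from the symmetric diol 2 by etherification of the unflanked hydroxyl, and 2 by reduction of quinone 1.

## Alternatives that were turned down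

**Alternative 1:** The disconnection is the C2=C3 bond of a pyranone on the lower half, made before ring B and the stereocentre exist.

- Forward key step: the keto-ylide A2, which carries an aryl formate ortho to the ylide-bearing acyl group, is heated in toluene. The ylide carbon adds to the formate carbonyl, the phosphine oxide leaves, and the 2-unsubstituted chromone A1 results, already linked to the dibenzyl flavone through the diaryl ether.
- For: the closure is neutral. The acyl position is fixed in advance, so O5 (benzyl) and O7 (methyl) are differentiated from the start and no selective demethylation is needed. C2 would be introduced afterwards by a catalyst-controlled conjugate arylation and would never meet acid. On these two points it is stronger than the chosen route.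
- Against: A2 is a pentasubstituted, unsymmetrical benzene with four different oxygen functions, one of them a labile aryl formate. Ylide attack on an ester carbonyl is slow and needs prolonged heating. The closure builds neither the flavone nor the stereocentre, so the real difficulty moves to a conjugate addition onto a 5,6,7-trioxygenated, peri-substituted, electron-rich chromone.
- Comparison: both symmetric rings are left unused, every oxygen must be differentiated by hand, and the step count rises. The chosen strategy offers two regiochemically automatic acylations on symmetric rings, with 9 used as purchased.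

**Alternative 2:** The central disconnection is C4–C4a of the flavanone.

- Forward key step: the (S)-3-aryloxy-3-arylpropanoic acid is activated as its mixed trifluoroacetic anhydride and acylates ring A, symmetric as its 5,7-dimethyl ether, to give A3.
- For: the chemistry is sound, and the chosen route uses exactly this closure as step 14. A3 is the same compound as 23 and its acid is 21. On the flavanone half this alternative is therefore as strong as the chosen strategy.
- Against: as the organising disconnection it puts the main risk of the synthesis at the one step in which the stereocentre is exposed to acid. It also leaves open how the flavone half is built. A conventional route through a pre-acylated, differentially protected phloroglucinol unit would need a base-mediated acyl transfer and a cyclodehydration on top of the preparation of that unit.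
- Comparison: the chosen strategy answers the open question with a second acylation of the same kind on a second symmetric ring. One reagent and one mechanistic idea serve both heterocycles, the flavone is assembled from a propiolate and unmodified 9 in three operations, and the stereocentre enters only after the achiral key step.

**Alternative 3:** The bond cut is O1–C8a of flavanone ring C.

- Forward key step: the anti 1,3-diol A5, obtained by asymmetric hydrogenation and carrying a bromine at the future C8a, is treated with CuI, 1,10-phenanthroline and Cs2CO3. The C2 alkoxide couples with the aryl bromide in a six-membered Ullmann-type etherification (the C4 alkoxide could only form a four-membered ring) and gives the flavan-4-ol A4, which would then be oxidised at C4.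
- For: C2 is set by hydrogenation and takes no part in any substitution. There is no inversion step and no acid-labile benzylic aryl ether under acylating conditions. On stereochemical security it is safer than the chosen route.
- Against: A5 is a pentasubstituted bromoarene in which the symmetry of ring A has been broken before the ring is closed. It needs a double asymmetric hydrogenation that controls both carbinol centres although one carbonyl group is flanked by two ortho substituents and an aryl bromide and a flavone enone are present. Hot carbonate and copper act on two benzylic alcohols. The C4 stereocentre is made only to be erased by reoxidation.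
- Comparison: this is a redox detour of several extra operations on the most valuable intermediate. The chosen strategy reaches the ketone oxidation state directly and pays with one inversion step, whose risk is contained by the electron-poor carbonate on ring B.

Key step: step 8

## Route

Remark: the sense of induction in step 11 is taken from the usual model for aryl ketones with RuCl[(R,R)-TsDPEN](p-cymene); the configuration of 19 is to be confirmed before step 12 and the catalyst antipode exchanged if necessary.

Remark: 3,5-bis(benzyloxy)phenol 9 and tert-butyl diazoacetate 17 are treated as purchasable.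

Step 1
Reactants: 1 2,6-dimethoxy-1,4-benzoquinone
Product: 2 2,6-dimethoxybenzene-1,4-diol
Conditions: Na2S2O4, EtOAc/H2O, rt
Reagents that add atoms: none
Why: Dithionite reduction of a 1,4-benzoquinone to the hydroquinone is fast in a two-phase system; the air-sensitive diol is used at once under argon.

Step 2
Reactants: 2 2,6-dimethoxybenzene-1,4-diol
Product: 3 2,6-dimethoxy-4-[(4-methoxybenzyl)oxy]phenol
Conditions: 4-methoxybenzyl chloride (1.0 equiv), K2CO3 (1.0 equiv), DMF, Ar, 0 °C → rt
Reagents that add atoms: 4-methoxybenzyl chloride, COc1ccc(CCl)cc1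
Why: Williamson etherification with one equivalent of base; the 4-hydroxyl is more acidic (two meta methoxy groups) and unhindered, whereas the 1-hydroxyl is flanked by and hydrogen-bonded to two methoxy groups, so the 4-phenoxide should form and alkylate first.

Step 3
Reactants: 3 2,6-dimethoxy-4-[(4-methoxybenzyl)oxy]phenol; 4 4-fluorobenzaldehyde
Product: 5 4-{2,6-dimethoxy-4-[(4-methoxybenzyl)oxy]phenoxy}benzaldehyde
Conditions: K2CO3, DMF, Ar, 110 °C
Reagents that add atoms: none
Why: Nucleophilic aromatic substitution; the para formyl group stabilises the Meisenheimer intermediate and fluoride is the best leaving group for this mechanism. The only free hydroxyl of 3 is the flanked one, so the hindered diaryl ether forms without regiochemical doubt.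

Step 4
Reactants: 5 4-{2,6-dimethoxy-4-[(4-methoxybenzyl)oxy]phenoxy}benzaldehyde
Product: 6 2-[4-(2,2-dibromoethenyl)phenoxy]-1,3-dimethoxy-5-[(4-methoxybenzyl)oxy]benzene
Conditions: CBr4, PPh3, Zn, CH2Cl2, rt
Reagents that add atoms: carbon tetrabromide, BrC(Br)(Br)Br
Why: First stage of the Corey–Fuchs homologation, a Wittig reaction of the dibromomethylene ylide; generating the ylide with zinc keeps the medium neutral and spares the 4-methoxybenzyl ether.

Step 5
Reactants: 6 2-[4-(2,2-dibromoethenyl)phenoxy]-1,3-dimethoxy-5-[(4-methoxybenzyl)oxy]benzene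
Product: 8 tert-butyl 3-(4-{2,6-dimethoxy-4-[(4-methoxybenzyl)oxy]phenoxy}phenyl)prop-2-ynoate, via lithium acetylide 7 (not isolated)
Conditions: n-BuLi (2.1 equiv), THF, −78 °C; then Boc2O, −78 → 0 °C
Reagents that add atoms: di-tert-butyl dicarbonate, CC(C)(C)OC(=O)OC(=O)OC(C)(C)C
Why: Second stage of the Corey–Fuchs sequence: bromine–lithium exchange, α-elimination with 1,2-shift and deprotonation by the second equivalent give acetylide 7. Acylation of a lithium acetylide by Boc2O at low temperature is a standard route to tert-butyl ynoates.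

Step 6
Reactants: 8 tert-butyl 3-(4-{2,6-dimethoxy-4-[(4-methoxybenzyl)oxy]phenoxy}phenyl)prop-2-ynoate; 9 3,5-bis(benzyloxy)phenol
Product: 10 tert-butyl (2Z)-3-[3,5-bis(benzyloxy)phenoxy]-3-(4-{2,6-dimethoxy-4-[(4-methoxybenzyl)oxy]phenoxy}phenyl)prop-2-enoate
Conditions: Cs2CO3 (cat.), DMF, 70 °C
Reagents that add atoms: none
Why: Base-mediated conjugate addition of a phenoxide to an arylpropiolate, the first half of the Ruhemann flavone synthesis. Anti addition across the triple bond places aryloxy and ester groups cis (Z); any E isomer is of little consequence because this push–pull alkene can equilibrate under the acid of steps 7 and 8.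

Step 7
Reactants: 10 tert-butyl (2Z)-3-[3,5-bis(benzyloxy)phenoxy]-3-(4-{2,6-dimethoxy-4-[(4-methoxybenzyl)oxy]phenoxy}phenyl)prop-2-enoate
Product: 11 (2Z)-3-[3,5-bis(benzyloxy)phenoxy]-3-[4-(4-hydroxy-2,6-dimethoxyphenoxy)phenyl]prop-2-enoic acid
Conditions: TFA/CH2Cl2 (1:4), 1,3,5-trimethoxybenzene, 0 °C → rt
Reagents that add atoms: none
Why: Acidolysis removes the tert-butyl ester as isobutene and the 4-methoxybenzyl ether as its stabilised cation, which 1,3,5-trimethoxybenzene traps before it can alkylate the electron-rich rings. Benzyl ethers and the vinylogous carbonate should be stable to anhydrous TFA at this temperature.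

Step 8
Reactants: 11 (2Z)-3-[3,5-bis(benzyloxy)phenoxy]-3-[4-(4-hydroxy-2,6-dimethoxyphenoxy)phenyl]prop-2-enoic acid
Product: 14 5,7-bis(benzyloxy)-2-[4-(4-hydroxy-2,6-dimethoxyphenoxy)phenyl]-4H-chromen-4-one, via bis(trifluoroacetyl) mixed anhydride 12 (not isolated), via flavone aryl trifluoroacetate 13 (not isolated)
Conditions: TFAA (3 equiv), CH2Cl2, 0 °C → rt; then MeOH, rt
Reagents that add atoms: none
Why: TFAA converts the carboxylic acid into its mixed anhydride and at the same time esterifies the free phenol (12), which removes that ring as a competing nucleophile. The anhydride carbonyl, or the acylium ion derived from it, is attacked by an ortho carbon of the 3,5-bis(benzyloxy)phenoxy ring, and loss of a proton from the Wheland intermediate gives the pyranone with the new bond flavone C4–C4a. The closest known reaction is the Ruhemann flavone synthesis, the acid-induced cyclisation of β-aryloxycinnamic acids, run here through a trifluoroacetic mixed anhydride as in standard intramolecular Friedel–Crafts acylations. The ring closes in a 6-exo-trig mode at the anhydride carbonyl (6-exo-dig if the free acylium ion reacts), with the attacking arene bond inside the new six-membered ring. No stereocentre is formed. The step needs a chromone and not an indenone, and a single regioisomer: the Z geometry holds the acyl group beside the aryloxy ring, whose ortho carbons are activated by three oxygens, whereas the para-phenylene ring would have to react meta to its only donor, and the two ortho carbons are identical by symmetry while the para carbon cannot be reached. Methanol in the work-up cleaves aryl trifluoroacetate 13 and returns the phenol.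

Step 9
Reactants: 15 4-hydroxybenzaldehyde
Product: 16 benzyl 4-formylphenyl carbonate
Conditions: benzyl chloroformate, Et3N, CH2Cl2, 0 °C
Reagents that add atoms: benzyl chloroformate, O=C(Cl)OCc1ccccc1
Why: Acylation of the phenol with a chloroformate. The benzyl carbonate makes ring B electron-poor for steps 12 to 15 and is removed later by neutral hydrogenolysis.

Step 10
Reactants: 16 benzyl 4-formylphenyl carbonate; 17 tert-butyl diazoacetate
Product: 18 tert-butyl 3-{4-[(benzyloxycarbonyl)oxy]phenyl}-3-oxopropanoate
Conditions: SnCl2 (10 mol%), CH2Cl2, rt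
Reagents that add atoms: none
Why: Roskamp reaction: the Lewis acid activates the aldehyde, the diazo carbon adds, and a 1,2-hydride shift with loss of N2 gives the β-keto ester. An electron-poor aryl group favours hydride over aryl migration, and the conditions are neutral enough for the carbonate.

Step 11
Reactants: 18 tert-butyl 3-{4-[(benzyloxycarbonyl)oxy]phenyl}-3-oxopropanoate
Product: 19 tert-butyl (3R)-3-{4-[(benzyloxycarbonyl)oxy]phenyl}-3-hydroxypropanoate
Conditions: RuCl[(R,R)-TsDPEN](p-cymene) (1 mol%), HCO2H/Et3N (5:2), CH2Cl2, 30 °C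
Reagents that add atoms: none
Why: Noyori asymmetric transfer hydrogenation of an aryl ketone. The (R,R)-catalyst should deliver hydride to the face that gives the (R)-carbinol, by analogy with acetophenone, the aryl group ranking above the CH2CO2tBu arm as phenyl does above methyl. Carbonate and tert-butyl ester should be inert to the buffered formic acid.

Step 12
Reactants: 14 5,7-bis(benzyloxy)-2-[4-(4-hydroxy-2,6-dimethoxyphenoxy)phenyl]-4H-chromen-4-one; 19 tert-butyl (3R)-3-{4-[(benzyloxycarbonyl)oxy]phenyl}-3-hydroxypropanoate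
Product: 20 tert-butyl (3S)-3-(4-{4-[5,7-bis(benzyloxy)-4-oxo-4H-chromen-2-yl]phenoxy}-3,5-dimethoxyphenoxy)-3-{4-[(benzyloxycarbonyl)oxy]phenyl}propanoate
Conditions: PPh3, DIAD, THF, 0 °C → rt
Reagents that add atoms: none
Why: Mitsunobu etherification: the alcohol is activated as its alkoxyphosphonium ion and displaced by the phenoxide of 14 in an SN2 step, so the (R)-carbinol becomes the (S)-aryl ether. The electron-withdrawing carbonate disfavours the SN1 pathway that would erode configuration, and 14 has only one free hydroxyl.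

Step 13
Reactants: 20 tert-butyl (3S)-3-(4-{4-[5,7-bis(benzyloxy)-4-oxo-4H-chromen-2-yl]phenoxy}-3,5-dimethoxyphenoxy)-3-{4-[(benzyloxycarbonyl)oxy]phenyl}propanoate
Product: 21 (3S)-3-(4-{4-[5,7-bis(benzyloxy)-4-oxo-4H-chromen-2-yl]phenoxy}-3,5-dimethoxyphenoxy)-3-{4-[(benzyloxycarbonyl)oxy]phenyl}propanoic acid
Conditions: TFA/CH2Cl2 (1:4), 0 °C
Reagents that add atoms: none
Why: Acidolysis of the tert-butyl ester. Acid is chosen over saponification because base would eliminate the β-aryloxy group and cleave the carbonate, and the carbonate keeps the benzylic C–O bond from ionising.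

Step 14
Reactants: 21 (3S)-3-(4-{4-[5,7-bis(benzyloxy)-4-oxo-4H-chromen-2-yl]phenoxy}-3,5-dimethoxyphenoxy)-3-{4-[(benzyloxycarbonyl)oxy]phenyl}propanoic acid
Product: 23 benzyl 4-[(2S)-6-{4-[5,7-bis(benzyloxy)-4-oxo-4H-chromen-2-yl]phenoxy}-5,7-dimethoxy-4-oxo-3,4-dihydro-2H-chromen-2-yl]phenyl carbonate, via mixed trifluoroacetic anhydride 22 (not isolated)
Conditions: TFAA (2 equiv), CH2Cl2, 0 °C → rt
Reagents that add atoms: none
Why: Intramolecular Friedel–Crafts acylation through mixed anhydride 22, the standard route from 3-aryloxypropanoic acids to chroman-4-ones. The two carbons ortho to the ether oxygen are equivalent and each is ortho, ortho and para to an oxygen, so one flavanone should form. C2 takes no part in the bond formation and keeps its configuration.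

Step 15
Reactants: 23 benzyl 4-[(2S)-6-{4-[5,7-bis(benzyloxy)-4-oxo-4H-chromen-2-yl]phenoxy}-5,7-dimethoxy-4-oxo-3,4-dihydro-2H-chromen-2-yl]phenyl carbonate
Product: 24 benzyl 4-[(2S)-6-[4-(5,7-dihydroxy-4-oxo-4H-chromen-2-yl)phenoxy]-5-hydroxy-7-methoxy-4-oxo-3,4-dihydro-2H-chromen-2-yl]phenyl carbonate
Conditions: BCl3 (excess), pentamethylbenzene, CH2Cl2, −78 → 0 °C; then MeOH/H2O
Reagents that add atoms: none
Why: BCl3 with pentamethylbenzene as cation scavenger cleaves aryl benzyl ethers at low temperature, and BCl3 bound to the flavanone C4 carbonyl cleaves only the peri C5 methyl ether through a six-membered chelate. The C7 methyl ether is not chelated and should remain; any carbonate lost here converges on the target in step 16.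

Step 16
Reactants: 24 benzyl 4-[(2S)-6-[4-(5,7-dihydroxy-4-oxo-4H-chromen-2-yl)phenoxy]-5-hydroxy-7-methoxy-4-oxo-3,4-dihydro-2H-chromen-2-yl]phenyl carbonate
Product: 25 (2S)-6-[4-(5,7-dihydroxy-4-oxo-4H-chromen-2-yl)phenoxy]-5-hydroxy-2-(4-hydroxyphenyl)-7-methoxy-2,3-dihydro-4H-chromen-4-one
Conditions: H2 (1 atm), Pd/C (10% Pd on carbon), EtOAc/THF, rt
Reagents that add atoms: none
Why: Hydrogenolysis of the benzyl carbonate gives the carbonic acid, which loses CO2 to leave the phenol. Neutral conditions at room temperature should leave C2, the flavone double bond and the benzylic C2–O1 bond untouched if the reaction is stopped at full conversion.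

## Compound list

1 | 2,6-dimethoxy-1,4-benzoquinone | COC1=CC(=O)C=C(OC)C1=O | starting material
2 | 2,6-dimethoxybenzene-1,4-diol | COc1cc(O)cc(OC)c1O | intermediate
3 | 2,6-dimethoxy-4-[(4-methoxybenzyl)oxy]phenol | COc1ccc(COc2cc(OC)c(O)c(OC)c2)cc1 | intermediate
4 | 4-fluorobenzaldehyde | O=Cc1ccc(F)cc1 | starting material
5 | 4-{2,6-dimethoxy-4-[(4-methoxybenzyl)oxy]phenoxy}benzaldehyde | COc1ccc(COc2cc(OC)c(Oc3ccc(C=O)cc3)c(OC)c2)cc1 | intermediate
6 | 2-[4-(2,2-dibromoethenyl)phenoxy]-1,3-dimethoxy-5-[(4-methoxybenzyl)oxy]benzene | COc1ccc(COc2cc(OC)c(Oc3ccc(C=C(Br)Br)cc3)c(OC)c2)cc1 | intermediate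
7 | lithium acetylide, [(4-{2,6-dimethoxy-4-[(4-methoxybenzyl)oxy]phenoxy}phenyl)ethynyl]lithium | COc1ccc(COc2cc(OC)c(Oc3ccc(C#C[Li])cc3)c(OC)c2)cc1 | intermediate
8 | tert-butyl 3-(4-{2,6-dimethoxy-4-[(4-methoxybenzyl)oxy]phenoxy}phenyl)prop-2-ynoate | COc1ccc(COc2cc(OC)c(Oc3ccc(C#CC(=O)OC(C)(C)C)cc3)c(OC)c2)cc1 | intermediate
9 | 3,5-bis(benzyloxy)phenol | Oc1cc(OCc2ccccc2)cc(OCc2ccccc2)c1 | starting material
10 | tert-butyl (2Z)-3-[3,5-bis(benzyloxy)phenoxy]-3-(4-{2,6-dimethoxy-4-[(4-methoxybenzyl)oxy]phenoxy}phenyl)prop-2-enoate | CC(C)(C)OC(=O)/C=C(\Oc1cc(OCc2ccccc2)cc(OCc2ccccc2)c1)c1ccc(Oc2c(OC)cc(OCc3ccc(OC)cc3)cc2OC)cc1 | intermediate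
11 | (2Z)-3-[3,5-bis(benzyloxy)phenoxy]-3-[4-(4-hydroxy-2,6-dimethoxyphenoxy)phenyl]prop-2-enoic acid | OC(=O)/C=C(\Oc1cc(OCc2ccccc2)cc(OCc2ccccc2)c1)c1ccc(Oc2c(OC)cc(O)cc2OC)cc1 | intermediate
12 | (2Z)-3-[3,5-bis(benzyloxy)phenoxy]-3-(4-{2,6-dimethoxy-4-[(trifluoroacetyl)oxy]phenoxy}phenyl)prop-2-enoic trifluoroacetic anhydride | O=C(OC(=O)C(F)(F)F)/C=C(\Oc1cc(OCc2ccccc2)cc(OCc2ccccc2)c1)c1ccc(Oc2c(OC)cc(OC(=O)C(F)(F)F)cc2OC)cc1 | intermediate
13 | 4-{4-[5,7-bis(benzyloxy)-4-oxo-4H-chromen-2-yl]phenoxy}-3,5-dimethoxyphenyl trifluoroacetate | O=c1cc(-c2ccc(Oc3c(OC)cc(OC(=O)C(F)(F)F)cc3OC)cc2)oc2cc(OCc3ccccc3)cc(OCc3ccccc3)c12 | intermediate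
14 | 5,7-bis(benzyloxy)-2-[4-(4-hydroxy-2,6-dimethoxyphenoxy)phenyl]-4H-chromen-4-one | O=c1cc(-c2ccc(Oc3c(OC)cc(O)cc3OC)cc2)oc2cc(OCc3ccccc3)cc(OCc3ccccc3)c12 | intermediate
15 | 4-hydroxybenzaldehyde | O=Cc1ccc(O)cc1 | starting material
16 | benzyl 4-formylphenyl carbonate | O=Cc1ccc(OC(=O)OCc2ccccc2)cc1 | intermediate
17 | tert-butyl diazoacetate | CC(C)(C)OC(=O)C=[N+]=[N-] | starting material
18 | tert-butyl 3-{4-[(benzyloxycarbonyl)oxy]phenyl}-3-oxopropanoate | CC(C)(C)OC(=O)CC(=O)c1ccc(OC(=O)OCc2ccccc2)cc1 | intermediate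
19 | tert-butyl (3R)-3-{4-[(benzyloxycarbonyl)oxy]phenyl}-3-hydroxypropanoate | CC(C)(C)OC(=O)C[C@@H](O)c1ccc(OC(=O)OCc2ccccc2)cc1 | intermediate
20 | tert-butyl (3S)-3-(4-{4-[5,7-bis(benzyloxy)-4-oxo-4H-chromen-2-yl]phenoxy}-3,5-dimethoxyphenoxy)-3-{4-[(benzyloxycarbonyl)oxy]phenyl}propanoate | CC(C)(C)OC(=O)C[C@@H](c1ccc(OC(=O)OCc2ccccc2)cc1)Oc1cc(OC)c(Oc2ccc(-c3cc(=O)c4c(OCc5ccccc5)cc(OCc5ccccc5)cc4o3)cc2)c(OC)c1 | intermediate
21 | (3S)-3-(4-{4-[5,7-bis(benzyloxy)-4-oxo-4H-chromen-2-yl]phenoxy}-3,5-dimethoxyphenoxy)-3-{4-[(benzyloxycarbonyl)oxy]phenyl}propanoic acid | OC(=O)C[C@@H](c1ccc(OC(=O)OCc2ccccc2)cc1)Oc1cc(OC)c(Oc2ccc(-c3cc(=O)c4c(OCc5ccccc5)cc(OCc5ccccc5)cc4o3)cc2)c(OC)c1 | intermediate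
22 | (3S)-3-(4-{4-[5,7-bis(benzyloxy)-4-oxo-4H-chromen-2-yl]phenoxy}-3,5-dimethoxyphenoxy)-3-{4-[(benzyloxycarbonyl)oxy]phenyl}propanoic trifluoroacetic anhydride | O=C(C[C@@H](c1ccc(OC(=O)OCc2ccccc2)cc1)Oc1cc(OC)c(Oc2ccc(-c3cc(=O)c4c(OCc5ccccc5)cc(OCc5ccccc5)cc4o3)cc2)c(OC)c1)OC(=O)C(F)(F)F | intermediate
23 | benzyl 4-[(2S)-6-{4-[5,7-bis(benzyloxy)-4-oxo-4H-chromen-2-yl]phenoxy}-5,7-dimethoxy-4-oxo-3,4-dihydro-2H-chromen-2-yl]phenyl carbonate | COc1cc2c(c(OC)c1Oc1ccc(-c3cc(=O)c4c(OCc5ccccc5)cc(OCc5ccccc5)cc4o3)cc1)C(=O)C[C@@H](c1ccc(OC(=O)OCc3ccccc3)cc1)O2 | intermediate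
24 | benzyl 4-[(2S)-6-[4-(5,7-dihydroxy-4-oxo-4H-chromen-2-yl)phenoxy]-5-hydroxy-7-methoxy-4-oxo-3,4-dihydro-2H-chromen-2-yl]phenyl carbonate | COc1cc2c(c(O)c1Oc1ccc(-c3cc(=O)c4c(O)cc(O)cc4o3)cc1)C(=O)C[C@@H](c1ccc(OC(=O)OCc3ccccc3)cc1)O2 | intermediate
25 | (2S)-6-[4-(5,7-dihydroxy-4-oxo-4H-chromen-2-yl)phenoxy]-5-hydroxy-2-(4-hydroxyphenyl)-7-methoxy-2,3-dihydro-4H-chromen-4-one (CNP0269971.1) | COc1cc2c(c(O)c1Oc1ccc(-c3cc(=O)c4c(O)cc(O)cc4o3)cc1)C(=O)C[C@@H](c1ccc(O)cc1)O2 | target

## Step count and least certain steps

Total step count: 16. Longest linear sequence: 13 steps (steps 1 to 8 and 12 to 16); the side branch to 19 is 3 steps (steps 9 to 11).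

**Step 8 (key step).** The acyl carbon of 12 is a vinylogous carbonate and so a weaker electrophile than a saturated mixed anhydride. If acylation is slow, excess anhydride may trifluoroacetylate the phloroglucinol ring, or the acid formed may cleave the peri benzyl ether once the chromone carbonyl exists. The fallback sets out from aldehyde 5 and returns at 14. Claisen–Schmidt condensation of 5 with purchased 1-[2,4-bis(benzyloxy)-6-hydroxyphenyl]ethanone F1 (KOH, EtOH, rt) should give the chalcone (2E)-1-[2,4-bis(benzyloxy)-6-hydroxyphenyl]-3-(4-{2,6-dimethoxy-4-[(4-methoxybenzyl)oxy]phenoxy}phenyl)prop-2-en-1-one F2. Oxidative cyclisation with catalytic I2 in DMSO at 120 °C should give 5,7-bis(benzyloxy)-2-(4-{2,6-dimethoxy-4-[(4-methoxybenzyl)oxy]phenoxy}phenyl)-4H-chromen-4-one F3. TFA with 1,3,5-trimethoxybenzene, as in step 7, then removes the 4-methoxybenzyl group to give 14.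

**Step 2.** Discrimination between the two hydroxyls may be incomplete, with over-alkylation and reoxidation of the diol on contact with air. The fallback sets out from diol 2 and returns at 5; it puts the regiochemical decision on an acylation, where steric control is stronger. Pivaloyl chloride and pyridine at −20 °C should acylate only the unflanked hydroxyl to give 4-hydroxy-3,5-dimethoxyphenyl 2,2-dimethylpropanoate F4. Substitution on 4 (K2CO3, DMF, 90 °C) gives 4-(4-formylphenoxy)-3,5-dimethoxyphenyl 2,2-dimethylpropanoate F5. Methanolysis (K2CO3, MeOH) gives 4-(4-hydroxy-2,6-dimethoxyphenoxy)benzaldehyde F6, and 4-methoxybenzyl chloride with K2CO3 in DMF then gives 5.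

**Step 10.** Insertion into an aromatic aldehyde is slower than into an aliphatic one, so aryl migration and self-condensation of the diazo ester may compete. The fallback sets out from 16 and returns at 18. A Reformatsky reaction (Zn, tert-butyl bromoacetate, THF) gives racemic tert-butyl 3-{4-[(benzyloxycarbonyl)oxy]phenyl}-3-hydroxypropanoate F7, which Dess–Martin periodinane oxidises to 18.

**Step 12.** The activated β-hydroxy ester has acidic α-hydrogens, so dehydration may compete with substitution, and some ionisation at the benzylic carbon would erode the configuration. The fallback sets out from 16 and returns at acid 21; it removes the acidic α-hydrogens from the Mitsunobu substrate.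

- Keck allylation of 16 (allyltributylstannane, Ti(OiPr)4, the BINOL antipode that gives the (R)-alcohol, 4 Å sieves, CH2Cl2) gives benzyl 4-[(1R)-1-hydroxybut-3-en-1-yl]phenyl carbonate F8.
- Mitsunobu reaction with 14 (PPh3, DIAD, THF) gives benzyl 4-[(1S)-1-(4-{4-[5,7-bis(benzyloxy)-4-oxo-4H-chromen-2-yl]phenoxy}-3,5-dimethoxyphenoxy)but-3-en-1-yl]phenyl carbonate F9.
- Dihydroxylation and diol cleavage (OsO4 cat., N-methylmorpholine N-oxide, then NaIO4) gives (3S)-3-(4-{4-[5,7-bis(benzyloxy)-4-oxo-4H-chromen-2-yl]phenoxy}-3,5-dimethoxyphenoxy)-3-{4-[(benzyloxycarbonyl)oxy]phenyl}propanal F10.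
- Pinnick oxidation (NaClO2, NaH2PO4, 2-methylbut-2-ene) gives 21.

**Step 14.** The attacking carbon is flanked by two substituents. If acylation is slower than expected, the activated acid may lose phenol 14 by retro-oxa-Michael elimination, or the benzylic C–O bond may ionise and erode C2. The fallback sets out from 14 and returns at 25; the stereocentre is then set by a catalyst in a C–C bond formation.

- C-acetylation ortho to the hydroxyl (Ac2O, BF3·OEt2), unambiguous because ring A is symmetric, gives 1-(3-{4-[5,7-bis(benzyloxy)-4-oxo-4H-chromen-2-yl]phenoxy}-6-hydroxy-2,4-dimethoxyphenyl)ethanone F11.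
- N,N-dimethylformamide dimethyl acetal gives the enaminone (2E)-1-(3-{4-[5,7-bis(benzyloxy)-4-oxo-4H-chromen-2-yl]phenoxy}-6-hydroxy-2,4-dimethoxyphenyl)-3-(dimethylamino)prop-2-en-1-one F12.
- Acid closes F12 to 6-{4-[5,7-bis(benzyloxy)-4-oxo-4H-chromen-2-yl]phenoxy}-5,7-dimethoxy-4H-chromen-4-one F13.
- Enantioselective conjugate addition of [4-(benzyloxy)phenyl]boronic acid F14 (Pd(OCOCF3)2, the t-BuPyOx antipode that gives the (S)-product, NH4PF6, H2O, ClCH2CH2Cl, 60 °C) gives (2S)-2-[4-(benzyloxy)phenyl]-6-{4-[5,7-bis(benzyloxy)-4-oxo-4H-chromen-2-yl]phenoxy}-5,7-dimethoxy-2,3-dihydro-4H-chromen-4-one F15.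
- The conditions of step 15 then remove all three benzyl ethers and the chelated methyl ether to give 25.

**Step 15.** Capture of the benzyl cations may be incomplete, leading to C-benzylation of the phloroglucinol rings. The C7 methyl ether, next to the diaryl ether oxygen, may be partly lost, and the Lewis acid may open ring C at C2–O1. The fallback sets out from 23 and returns at 25; it removes the benzyl groups without forming cations. Hydrogenolysis of 23 (H2, Pd/C, EtOAc/THF) gives (2S)-6-[4-(5,7-dihydroxy-4-oxo-4H-chromen-2-yl)phenoxy]-2-(4-hydroxyphenyl)-5,7-dimethoxy-2,3-dihydro-4H-chromen-4-one F16. Chelation-directed demethylation with AlCl3 in MeCN at rt, which then meets only methyl ethers, gives 25.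

## Further compounds

F1 | step 8 | 1-[2,4-bis(benzyloxy)-6-hydroxyphenyl]ethanone | CC(=O)c1c(O)cc(OCc2ccccc2)cc1OCc1ccccc1
F2 | step 8 | (2E)-1-[2,4-bis(benzyloxy)-6-hydroxyphenyl]-3-(4-{2,6-dimethoxy-4-[(4-methoxybenzyl)oxy]phenoxy}phenyl)prop-2-en-1-one | COc1ccc(COc2cc(OC)c(Oc3ccc(/C=C/C(=O)c4c(O)cc(OCc5ccccc5)cc4OCc4ccccc4)cc3)c(OC)c2)cc1
F3 | step 8 | 5,7-bis(benzyloxy)-2-(4-{2,6-dimethoxy-4-[(4-methoxybenzyl)oxy]phenoxy}phenyl)-4H-chromen-4-one | COc1ccc(COc2cc(OC)c(Oc3ccc(-c4cc(=O)c5c(OCc6ccccc6)cc(OCc6ccccc6)cc5o4)cc3)c(OC)c2)cc1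
F4 | step 2 | 4-hydroxy-3,5-dimethoxyphenyl 2,2-dimethylpropanoate | COc1cc(OC(=O)C(C)(C)C)cc(OC)c1O
F5 | step 2 | 4-(4-formylphenoxy)-3,5-dimethoxyphenyl 2,2-dimethylpropanoate | COc1cc(OC(=O)C(C)(C)C)cc(OC)c1Oc1ccc(C=O)cc1
F6 | step 2 | 4-(4-hydroxy-2,6-dimethoxyphenoxy)benzaldehyde | COc1cc(O)cc(OC)c1Oc1ccc(C=O)cc1
F7 | step 10 | racemic tert-butyl 3-{4-[(benzyloxycarbonyl)oxy]phenyl}-3-hydroxypropanoate | CC(C)(C)OC(=O)CC(O)c1ccc(OC(=O)OCc2ccccc2)cc1
F8 | step 12 | benzyl 4-[(1R)-1-hydroxybut-3-en-1-yl]phenyl carbonate | C=CC[C@@H](O)c1ccc(OC(=O)OCc2ccccc2)cc1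
F9 | step 12 | benzyl 4-[(1S)-1-(4-{4-[5,7-bis(benzyloxy)-4-oxo-4H-chromen-2-yl]phenoxy}-3,5-dimethoxyphenoxy)but-3-en-1-yl]phenyl carbonate | C=CC[C@@H](c1ccc(OC(=O)OCc2ccccc2)cc1)Oc1cc(OC)c(Oc2ccc(-c3cc(=O)c4c(OCc5ccccc5)cc(OCc5ccccc5)cc4o3)cc2)c(OC)c1
F10 | step 12 | (3S)-3-(4-{4-[5,7-bis(benzyloxy)-4-oxo-4H-chromen-2-yl]phenoxy}-3,5-dimethoxyphenoxy)-3-{4-[(benzyloxycarbonyl)oxy]phenyl}propanal | O=CC[C@@H](c1ccc(OC(=O)OCc2ccccc2)cc1)Oc1cc(OC)c(Oc2ccc(-c3cc(=O)c4c(OCc5ccccc5)cc(OCc5ccccc5)cc4o3)cc2)c(OC)c1
F11 | step 14 | 1-(3-{4-[5,7-bis(benzyloxy)-4-oxo-4H-chromen-2-yl]phenoxy}-6-hydroxy-2,4-dimethoxyphenyl)ethanone | CC(=O)c1c(O)cc(OC)c(Oc2ccc(-c3cc(=O)c4c(OCc5ccccc5)cc(OCc5ccccc5)cc4o3)cc2)c1OC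
F12 | step 14 | (2E)-1-(3-{4-[5,7-bis(benzyloxy)-4-oxo-4H-chromen-2-yl]phenoxy}-6-hydroxy-2,4-dimethoxyphenyl)-3-(dimethylamino)prop-2-en-1-one | CN(C)/C=C/C(=O)c1c(O)cc(OC)c(Oc2ccc(-c3cc(=O)c4c(OCc5ccccc5)cc(OCc5ccccc5)cc4o3)cc2)c1OC
F13 | step 14 | 6-{4-[5,7-bis(benzyloxy)-4-oxo-4H-chromen-2-yl]phenoxy}-5,7-dimethoxy-4H-chromen-4-one | COc1cc2occc(=O)c2c(OC)c1Oc1ccc(-c2cc(=O)c3c(OCc4ccccc4)cc(OCc4ccccc4)cc3o2)cc1
F14 | step 14 | [4-(benzyloxy)phenyl]boronic acid | OB(O)c1ccc(OCc2ccccc2)cc1
F15 | step 14 | (2S)-2-[4-(benzyloxy)phenyl]-6-{4-[5,7-bis(benzyloxy)-4-oxo-4H-chromen-2-yl]phenoxy}-5,7-dimethoxy-2,3-dihydro-4H-chromen-4-one | COc1cc2c(c(OC)c1Oc1ccc(-c3cc(=O)c4c(OCc5ccccc5)cc(OCc5ccccc5)cc4o3)cc1)C(=O)C[C@@H](c1ccc(OCc3ccccc3)cc1)O2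
F16 | step 15 | (2S)-6-[4-(5,7-dihydroxy-4-oxo-4H-chromen-2-yl)phenoxy]-2-(4-hydroxyphenyl)-5,7-dimethoxy-2,3-dihydro-4H-chromen-4-one | COc1cc2c(c(OC)c1Oc1ccc(-c3cc(=O)c4c(O)cc(O)cc4o3)cc1)C(=O)C[C@@H](c1ccc(O)cc1)O2
A1 | alternative 1 | 5-(benzyloxy)-6-{4-[5,7-bis(benzyloxy)-4-oxo-4H-chromen-2-yl]phenoxy}-7-methoxy-4H-chromen-4-one | COc1cc2occc(=O)c2c(OCc3ccccc3)c1Oc1ccc(-c2cc(=O)c3c(OCc4ccccc4)cc(OCc4ccccc4)cc3o2)cc1
A2 | alternative 1 | 3-(benzyloxy)-4-{4-[5,7-bis(benzyloxy)-4-oxo-4H-chromen-2-yl]phenoxy}-5-methoxy-2-[(triphenyl-λ5-phosphanylidene)acetyl]phenyl formate | COc1cc(OC=O)c(C(=O)C=P(c2ccccc2)(c2ccccc2)c2ccccc2)c(OCc2ccccc2)c1Oc1ccc(-c2cc(=O)c3c(OCc4ccccc4)cc(OCc4ccccc4)cc3o2)cc1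
A3 | alternative 2 | benzyl 4-[(2S)-6-{4-[5,7-bis(benzyloxy)-4-oxo-4H-chromen-2-yl]phenoxy}-5,7-dimethoxy-4-oxo-3,4-dihydro-2H-chromen-2-yl]phenyl carbonate | COc1cc2c(c(OC)c1Oc1ccc(-c3cc(=O)c4c(OCc5ccccc5)cc(OCc5ccccc5)cc4o3)cc1)C(=O)C[C@@H](c1ccc(OC(=O)OCc3ccccc3)cc1)O2
A4 | alternative 3 | (2S,4S)-2-[4-(benzyloxy)phenyl]-6-{4-[5,7-bis(benzyloxy)-4-oxo-4H-chromen-2-yl]phenoxy}-5,7-dimethoxy-3,4-dihydro-2H-chromen-4-ol | COc1cc2c(c(OC)c1Oc1ccc(-c3cc(=O)c4c(OCc5ccccc5)cc(OCc5ccccc5)cc4o3)cc1)[C@@H](O)C[C@@H](c1ccc(OCc3ccccc3)cc1)O2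
A5 | alternative 3 | (1S,3S)-1-[4-(benzyloxy)phenyl]-3-(3-{4-[5,7-bis(benzyloxy)-4-oxo-4H-chromen-2-yl]phenoxy}-6-bromo-2,4-dimethoxyphenyl)propane-1,3-diol | COc1cc(Br)c(c(OC)c1Oc1ccc(-c2cc(=O)c3c(OCc4ccccc4)cc(OCc4ccccc4)cc3o2)cc1)[C@@H](O)C[C@H](O)c1ccc(OCc2ccccc2)cc1
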